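Numbering: furo[3,4-c]furan core, C1, O2, C3 (syringyl), C3a (OH), C4, O5, C6 (guaiacyl), C6a; ring A holds O5, ring B holds O2. The route rests on cutting the syringyl ring from C3. Stripped of its aryl group, C3 is an acetal-level carbon between O2 and the C3a carbinol. The precursor is therefore a bicyclic lactol, used as both C3 epimers, and the partner is unprotected 2,6-dimethoxyphenol. One acid-catalysed, stereoconvergent Friedel–Crafts arylation sends both epimers through a single ring B oxocarbenium ion. It joins the halves para to the phenol OH and sets C3 on the convex face of the cis-fused bicycle, losing only water.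

Key step: step 6

Assumption: the (S,S) ligand of step 2 is taken to open the Si face of the aldehyde; if the sense proves opposite, the (R,R) ligand is used and nothing else changes.

Step 1
Reactants: 1 α-methylene-γ-butyrolactone
Product: 3 allylic bromide 3-(bromomethyl)furan-2(5H)-one, via dibromide 2 (not isolated)
Conditions: Br2, CH2Cl2, 0 °C; then Et3N, 0 °C to rt
Reagents that add atoms: bromine, BrBr
Why: Electrophilic addition of bromine to the 1,1-disubstituted alkene gives the vicinal dibromide, and amine-induced E2 loss of the tertiary bromide together with a ring C4 hydrogen gives the conjugated endocyclic butenolide that keeps the primary allylic bromide (bromination–dehydrobromination); no stereocentre survives.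

Step 2
Reactants: 3 3-(bromomethyl)furan-2(5H)-one; 4 O-tosylvanillin
Product: 6 (4R)-4-{(S)-hydroxy[3-methoxy-4-(tosyloxy)phenyl]methyl}-3-methylidenedihydrofuran-2(3H)-one, via silyl ether 5 (not isolated)
Conditions: CrCl2 (10 mol %), (S,S)-1,8-bis(4-isopropyl-4,5-dihydrooxazol-2-yl)-3,6-diphenylcarbazole (12 mol %), i-Pr2NEt (30 mol %), Mn powder (2 equiv), Me3SiCl (2 equiv), THF, rt; then 1 M HCl
Reagents that add atoms: chlorotrimethylsilane, C[Si](C)(C)Cl (its Me3Si group is carried only by 5 and is gone in 6)
Why: Catalytic asymmetric Nozaki–Hiyama–Kishi allylation: the allylchromium species made from 3 by divalent chromium (regenerated by Mn, released by Me3SiCl) adds through its ring carbon C4 in a closed six-membered chair transition state, where the ring-locked E-type geometry gives the anti relationship and the tridentate ligand directs attack to the Si face of the aldehyde, so that C6 (S) and C6a (R) of the target are set together.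

Step 3
Reactants: 6 α-methylene lactone alcohol
Product: 7 (3S,4R)-3-hydroxy-3-(hydroxymethyl)-4-{(S)-hydroxy[3-methoxy-4-(tosyloxy)phenyl]methyl}dihydrofuran-2(3H)-one
Conditions: OsO4 (2 mol %), NMO (1.5 equiv), acetone–H2O, 0 °C to rt
Reagents that add atoms: N-methylmorpholine N-oxide, C[N+]1([O-])CCOCC1; water, O
Why: Catalytic OsO4 syn-dihydroxylation with NMO as terminal oxidant: the reagent reaches the exocyclic alkene from the lactone face opposite to the bulky C4 side chain, which places the tertiary OH trans and the new CH2OH cis to that side chain and so sets C3a (S) of the target.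

Step 4
Reactants: 7 triol lactone
Product: 9 bicyclic hydroxy lactone (3aR,4S,6aS)-6a-hydroxy-4-[3-methoxy-4-(tosyloxy)phenyl]tetrahydro-1H,3H-furo[3,4-c]furan-1-one, via primary triflate 8 (not isolated)
Conditions: Tf2O (1.05 equiv), 2,6-lutidine (3 equiv), CH2Cl2, −78 °C to rt
Reagents that add atoms: triflic anhydride, O=S(=O)(OS(=O)(=O)C(F)(F)F)C(F)(F)F (its CF3SO2 group is carried only by 8 and is gone in 9)
Why: Selective sulfonylation of the only primary hydroxyl at low temperature and 5-exo-tet Williamson-type displacement by the neutral benzylic hydroxyl on the same lactone face close ring A with retention at C6, because no bond to a stereocentre is broken, while the hindered pyridine base avoids the alkoxides that could trigger translactonisation or Grob fragmentation.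

Step 5
Reactants: 9 bicyclic hydroxy lactone
Product: 10 bicyclic lactol (3aS,6S,6aR)-6-[3-methoxy-4-(tosyloxy)phenyl]tetrahydro-1H,3H-furo[3,4-c]furan-3,3a-diol (both C3 epimers)
Conditions: i-Bu2AlH (2.5 equiv), CH2Cl2, −78 °C; aq. potassium sodium tartrate
Reagents that add atoms: none
Why: Partial reduction of a lactone with i-Bu2AlH at low temperature: the first equivalent is consumed by the tertiary OH, the tetrahedral aluminium hemiacetal held by that neighbouring alkoxide survives until work-up, the aryl sulfonate is inert, and the C3 epimer mixture is of no consequence for step 6.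

Step 6
Reactants: 10 bicyclic lactol (both C3 epimers); 11 2,6-dimethoxyphenol (syringol)
Product: 13 O-tosylfraxiresinol (3R,3aS,6S,6aR), via oxocarbenium ion 12 (not isolated)
Conditions: Sc(OTf)3 (20 mol %), 11 (3 equiv), 4 Å molecular sieves, CH2Cl2, −20 °C to rt
Reagents that add atoms: none
Why: Sc(OTf)3 ionises the anomeric hydroxyl of either C3 epimer of 10 to the same ring B oxocarbenium ion 12 (O2=C3), the ring carbon of 11 para to its free OH attacks C3, and loss of a proton restores the arene; any O-aryl acetal formed at the hindered phenol oxygen re-ionises and drains into the C-aryl product. The closest known reaction type is the acid-catalysed Friedel–Crafts aryl C-glycosylation of phenols by lactols and glycosyl acetates, which is also known for simple furofuran lactols. No ring is closed, since rings A and B are already in place. The new stereocentre C3 is controlled by the cis-fused bicycle: the arene comes in on the convex face, syn to the small C3a hydroxyl and anti to the C4 methylene of ring A, which is also the inside attack preferred by five-membered oxocarbenium ions with a neighbouring oxygen, and this gives the exo aryl group of the (3R) configuration from both epimers. The step needs ionisation at C3 and not at the benzylic C6–O5 bond, which the electron-poor 4-tosyloxy group on the guaiacyl ring secures, and it needs para attack on 11, which is secured by the two methoxy groups that block both ortho positions and crowd the remaining two ring positions against the neopentyl-like cation. The C3a hydroxyl is left free on purpose, because an ester there would shield the convex face by participation, and the run is stopped once 10 is consumed so that the kinetic product does not re-ionise at C3–O2.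

Step 7
Reactants: 13 O-tosylfraxiresinol
Product: 14 fraxiresinol
Conditions: Mg turnings (10 equiv), MeOH, rt
Reagents that add atoms: none
Why: Reductive cleavage of the aryl sulfonate S–O bond by single-electron transfer from magnesium in methanol frees the guaiacyl phenol under conditions that touch neither the benzylic ethers nor any stereocentre.

Compound list
1 | α-methylene-γ-butyrolactone | C=C1CCOC1=O | starting material
2 | 3-bromo-3-(bromomethyl)dihydrofuran-2(3H)-one (racemic) | O=C1OCCC1(Br)CBr | intermediate
3 | 3-(bromomethyl)furan-2(5H)-one | O=C1OCC=C1CBr | intermediate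
4 | O-tosylvanillin (4-formyl-2-methoxyphenyl 4-methylbenzenesulfonate) | COc1cc(C=O)ccc1OS(=O)(=O)c1ccc(C)cc1 | starting material
5 | trimethylsilyl ether of 6 | C=C1C(=O)OC[C@@H]1[C@H](O[Si](C)(C)C)c1ccc(OS(=O)(=O)c2ccc(C)cc2)c(OC)c1 | intermediate
6 | (4R)-4-{(S)-hydroxy[3-methoxy-4-(tosyloxy)phenyl]methyl}-3-methylidenedihydrofuran-2(3H)-one | C=C1C(=O)OC[C@@H]1[C@H](O)c1ccc(OS(=O)(=O)c2ccc(C)cc2)c(OC)c1 | intermediate
7 | (3S,4R)-3-hydroxy-3-(hydroxymethyl)-4-{(S)-hydroxy[3-methoxy-4-(tosyloxy)phenyl]methyl}dihydrofuran-2(3H)-one | OC[C@]1(O)C(=O)OC[C@@H]1[C@H](O)c1ccc(OS(=O)(=O)c2ccc(C)cc2)c(OC)c1 | intermediate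
8 | primary triflate of 7 | O=S(=O)(OC[C@]1(O)C(=O)OC[C@@H]1[C@H](O)c1ccc(OS(=O)(=O)c2ccc(C)cc2)c(OC)c1)C(F)(F)F | intermediate
9 | (3aR,4S,6aS)-6a-hydroxy-4-[3-methoxy-4-(tosyloxy)phenyl]tetrahydro-1H,3H-furo[3,4-c]furan-1-one (its C1 is C3 of the target) | COc1cc([C@H]2OC[C@]3(O)C(=O)OC[C@H]23)ccc1OS(=O)(=O)c1ccc(C)cc1 | intermediate
10 | (3aS,6S,6aR)-6-[3-methoxy-4-(tosyloxy)phenyl]tetrahydro-1H,3H-furo[3,4-c]furan-3,3a-diol, both C3 epimers | COc1cc([C@H]2OC[C@]3(O)C(O)OC[C@H]23)ccc1OS(=O)(=O)c1ccc(C)cc1 | intermediate
11 | 2,6-dimethoxyphenol (syringol) | COc1cccc(OC)c1O | starting material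
12 | ring B oxocarbenium ion (O2=C3) derived from 10 | COc1cc([C@H]2OC[C@]3(O)C=[O+]C[C@H]23)ccc1OS(=O)(=O)c1ccc(C)cc1 | intermediate
13 | O-tosylfraxiresinol, (3R,3aS,6S,6aR)-3-(4-hydroxy-3,5-dimethoxyphenyl)-6-[3-methoxy-4-(tosyloxy)phenyl]tetrahydro-1H,3H-furo[3,4-c]furan-3a-ol | COc1cc([C@H]2OC[C@]3(O)[C@@H](c4cc(OC)c(O)c(OC)c4)OC[C@H]23)ccc1OS(=O)(=O)c1ccc(C)cc1 | intermediate
14 | fraxiresinol, (3R,3aS,6S,6aR)-3-(4-hydroxy-3,5-dimethoxyphenyl)-6-(4-hydroxy-3-methoxyphenyl)tetrahydro-1H,3H-furo[3,4-c]furan-3a-ol | COc1cc([C@H]2OC[C@]3(O)[C@@H](c4cc(OC)c(O)c(OC)c4)OC[C@H]23)ccc1O | target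

Total step count: 7. Longest linear sequence: 7 steps (1 → 3 → 6 → 7 → 9 → 10 → 13 → 14).

Steps most likely to fail

1. Step 6.
What may go wrong: competing attack through the methoxy-activated ring positions of 11. The syringyl-bearing C3–O2 bond may also re-ionise under the acid, with erosion of configuration or a second arylation.
Fallback (sets out from 10, comes back at 13): the same bond is made under basic conditions from a preformed aryl-metal whose carbon–metal bond fixes the ring position. Commercial 4-bromo-2,6-dimethoxyphenol is silylated (TBSCl, imidazole, DMF) to tert-butyl(4-bromo-2,6-dimethoxyphenoxy)dimethylsilane F1. Mg in THF turns it into the arylmagnesium bromide F2. An excess of F2 adds at −20 °C to the open hydroxy aldehyde form of 10 and should give the ring A triol F3 as a mixture of C3 carbinol epimers. Catalytic camphorsulfonic acid in CH2Cl2 ionises only this electron-rich benzylic carbinol. The C1 hydroxyl then closes ring B on the cation from the side that leaves the aryl group exo, and both epimers converge on the doubly protected fraxiresinol F4. Et3N·3HF in THF removes the silyl group and gives 13.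

2. Step 2.
What may go wrong: insufficient face selectivity of the chromium catalyst with this lactone-bearing allyl partner, or reductive pinacol coupling of the aldehyde by Mn and Me3SiCl.
Fallback (sets out from 3 and 4, comes back at 6): the metal is changed from chromium to boron, and the source of asymmetry from a ligand on the metal to a chiral Brønsted acid. Pd2(dba)3-catalysed borylation of 3 with B2pin2 in THF at 60 °C gives the primary allylboronate 3-[(pinacolboryl)methyl]furan-2(5H)-one F5. F5 is added to 4 in toluene under catalysis by the enantiomer of 3,3'-bis(2,4,6-triisopropylphenyl)-BINOL phosphoric acid that opens the Si face. This addition runs through the same closed chair and gives the pinacol boric ester of 6 F6, which aqueous work-up hydrolyses to 6.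

3. Step 4.
What may go wrong: competing sulfonylation of the benzylic hydroxyl, or closure of the tertiary hydroxyl onto the triflate so that the reaction stalls before ring A is formed.
Fallback (sets out from 7, comes back at 9): ring A is closed in two deliberate stages by way of the epoxide. Bu2SnO-catalysed monotosylation (TsCl, Et3N, CH2Cl2) marks the primary hydroxyl as the primary tosylate F7. DBU lets the acidic tertiary hydroxyl close the spiro epoxide F8 with its C3a–O bond untouched. Catalytic camphorsulfonic acid in CH2Cl2 then lets the neutral benzylic hydroxyl open the epoxide at its CH2 end, the carbonyl-bearing end being closed to attack, which gives 9.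

Further compounds
F1 | step 6 | tert-butyl(4-bromo-2,6-dimethoxyphenoxy)dimethylsilane | COc1cc(Br)cc(OC)c1O[Si](C)(C)C(C)(C)C
F2 | step 6 | arylmagnesium bromide, [4-(tert-butyldimethylsilyloxy)-3,5-dimethoxyphenyl]magnesium bromide | COc1cc([Mg]Br)cc(OC)c1O[Si](C)(C)C(C)(C)C
F3 | step 6 | ring A triol, (3S,4R,5S)-3-{[4-(tert-butyldimethylsilyloxy)-3,5-dimethoxyphenyl](hydroxy)methyl}-4-(hydroxymethyl)-5-[3-methoxy-4-(tosyloxy)phenyl]oxolan-3-ol, both carbinol epimers | COc1cc([C@H]2OC[C@](O)(C(O)c3cc(OC)c(O[Si](C)(C)C(C)(C)C)c(OC)c3)[C@@H]2CO)ccc1OS(=O)(=O)c1ccc(C)cc1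
F4 | step 6 | doubly protected fraxiresinol (syringyl O-TBS, guaiacyl O-tosyl) | COc1cc([C@H]2OC[C@]3(O)[C@@H](c4cc(OC)c(O[Si](C)(C)C(C)(C)C)c(OC)c4)OC[C@H]23)ccc1OS(=O)(=O)c1ccc(C)cc1
F5 | step 2 | 3-[(pinacolboryl)methyl]furan-2(5H)-one | O=C1OCC=C1CB1OC(C)(C)C(C)(C)O1
F6 | step 2 | pinacol boric ester of 6 | C=C1C(=O)OC[C@@H]1[C@H](OB1OC(C)(C)C(C)(C)O1)c1ccc(OS(=O)(=O)c2ccc(C)cc2)c(OC)c1
F7 | step 4 | primary tosylate of 7 | Cc1ccc(cc1)S(=O)(=O)OC[C@]1(O)C(=O)OC[C@@H]1[C@H](O)c1ccc(OS(=O)(=O)c2ccc(C)cc2)c(OC)c1
F8 | step 4 | spiro epoxide, 1,5-dioxaspiro[2.4]heptan-4-one carrying the (S)-hydroxy(aryl)methyl group at C7 | C1O[C@]12C(=O)OC[C@@H]2[C@H](O)c1ccc(OS(=O)(=O)c2ccc(C)cc2)c(OC)c1
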